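**Retrosynthetic overview**
1. The azonine ring is closed last through the N–C1 bond: the amine on the C9 chain displaces a chloride at C1.
2. The cyclopentenone ring and the (E)-C3=C4 bond come from a Rh-catalysed alkyne hydroacylation (C4–C5 bond). The alkyne carbon C4 is a former lactone carbonyl (lactone → lactol → alkyne → chain extension with oxirane).
3. The cyclohexane ring is made first: one [4+2] cycloaddition of a 4-silyloxy-2-pyranone (from triacetic acid lactone) with an (E)-enal forms C8–C15 and C7–C12. The formyl group on C8 is traceless (decarbonylation).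
4. Enabling feature: in the cyclohexane ring the methyl- and acetoxy-bearing carbon C15 and the quaternary carbon C12 are 1,4-related, C13 between them is oxygenated, and the C15 oxygen is cis to C4 on C12. The array O–C15(CH3)=C14–C13(O)=C12–C4(=O) is therefore the ring of triacetic acid lactone, whose O–C(=O) bridge fixes that cis relationship.
5. Ring order: cyclohexane (inside a 2-oxabicyclo[2.2.2]octene) → cyclopentenone → azonine.

Key step: step 5

Remark: positions are named N–C1–C2–C3=C4, C4–C5(=O)–C6–C7, C7–C8–C15(CH3)–C14–C13–C12, C12–C11–C10–C9–N (cyclohexane ring = C7, C8, C15, C14, C13, C12); in this numbering the target is 7S,12S,13S,15S.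

**Step 1**
Reactants: 1 4-hydroxy-6-methyl-2H-pyran-2-one; 2 tert-butyl (3-oxopropyl)carbamate
Product: 3 tert-butyl [3-(4-hydroxy-6-methyl-2-oxo-2H-pyran-3-yl)propyl]carbamate
Conditions: diethyl 2,6-dimethyl-1,4-dihydropyridine-3,5-dicarboxylate (1.1 equiv), L-proline (20 mol%), CH2Cl2, rt
Reagents that add atoms: none
Why: Knoevenagel condensation at the nucleophilic C3 of the pyranone followed by in-situ conjugate hydride transfer from the Hantzsch ester (three-component reductive alkylation) should give clean mono-C-alkylation and installs C11–C9 with the nitrogen.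

**Step 2**
Reactants: 3 tert-butyl [3-(4-hydroxy-6-methyl-2-oxo-2H-pyran-3-yl)propyl]carbamate
Product: 4 tert-butyl {3-[6-methyl-2-oxo-4-(triisopropylsilyloxy)-2H-pyran-3-yl]propyl}carbamate
Conditions: i-Pr3SiOSO2CF3 (1.1 equiv), Et3N, CH2Cl2, −78 → 0 °C
Reagents that add atoms: triisopropylsilyl trifluoromethanesulfonate CC(C)[Si](OS(=O)(=O)C(F)(F)F)(C(C)C)C(C)C
Why: O-silylation of the vinylogous acid masks the C13 oxygen as a robust silyl enol ether and makes the pyranone an electron-rich 2-silyloxydiene.

**Step 3**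
Reactants: 5 but-3-en-1-ol
Product: 6 (but-3-en-1-yloxy)(tert-butyl)diphenylsilane
Conditions: t-BuPh2SiCl, imidazole, DMF, rt
Reagents that add atoms: tert-butyl(chloro)diphenylsilane CC(C)(C)[Si](Cl)(c1ccccc1)c1ccccc1
Why: Standard silyl ether formation protects the future C5 oxygen with a group that outlasts the later cleavage of the silyl enol ether.

**Step 4**
Reactants: 6 (but-3-en-1-yloxy)(tert-butyl)diphenylsilane; 7 (E)-but-2-enal
Product: 8 (E)-5-(tert-butyldiphenylsilyloxy)pent-2-enal
Conditions: second-generation Hoveyda–Grubbs catalyst (3 mol%), 7 (5 equiv), CH2Cl2, 40 °C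
Reagents that add atoms: none
Why: Olefin cross-metathesis of a terminal alkene with an enal partner should give the (E)-enal, with propene as the volatile co-product.

**Step 5**
Reactants: 4 tert-butyl {3-[6-methyl-2-oxo-4-(triisopropylsilyloxy)-2H-pyran-3-yl]propyl}carbamate; 8 (E)-5-(tert-butyldiphenylsilyloxy)pent-2-enal
Product: 9 bridged lactone aldehyde: 2-oxabicyclo[2.2.2]oct-5-en-3-one with 1-methyl, 4-[3-(Boc-amino)propyl], 5-triisopropylsilyloxy, 7-formyl (endo, syn to C5=C6) and 8-[2-(tert-butyldiphenylsilyloxy)ethyl] (exo, syn to the lactone bridge); absolute configuration as in the SMILES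
Conditions: 1-(2-methylphenyl)-3,3-diphenyltetrahydro-1H,3H-pyrrolo[1,2-c][1,3,2]oxazaborole (20 mol%, its enantiomer chosen for 9 as drawn), (CF3SO2)2NH (17 mol%), CH2Cl2, −78 → −40 °C
Reagents that add atoms: none
Why: Proposed new method: the aldehyde-bound oxazaborolidinium cation lowers the LUMO of 8 so that the 2-silyloxydiene embedded in 4 (C12=C13(OSi)–C14=C15) adds in an asynchronous normal-demand [4+2] cycloaddition, C12 (the nucleophilic pyranone C3) bonding to the enal β-carbon C7 and C15 to the α-carbon C8; the closest known reaction types are oxazaborolidinium-catalysed enantioselective Diels–Alder reactions of acyclic 2-silyloxy-1,3-dienes with α,β-enals and thermal cycloadditions of 2-pyranones to alkenes that keep the CO2 bridge. It closes one ring, the cyclohexene that becomes the cyclohexane of 24, by suprafacial [4+2] addition across C3 and C6 of the pyranone, whose own ring survives as the O–C(=O) bridge of a 2-oxabicyclo[2.2.2]octene. C12 and C15 are set together because the bridge must lie on one face, which places the C15 oxygen cis to C4 on C12; C7 is set by the endo transition state (formyl under the C13=C14 unit) together with the (E)-geometry of 8, which puts the C6 chain exo, on the side of the lactone bridge and cis to C4; the formyl-bearing C8 centre is temporary. The absolute sense comes from the catalyst, which is expected to shield one face of the s-trans enal so that the diene adds to the Re face at C7. The step needs regio-, endo- and facial selectivity and retention of the CO2 bridge: the C13 silyloxy group makes C12 the nucleophilic diene terminus, Lewis-acid activation reinforces the endo preference, and −78 to −40 °C is far below the temperature of CO2 extrusion.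

**Step 6**
Reactants: 9 bridged lactone aldehyde
Product: 10 bridged lactone with C8 as CH2: 2-oxabicyclo[2.2.2]oct-5-en-3-one with 1-methyl, 4-[3-(Boc-amino)propyl], 5-triisopropylsilyloxy and 8-exo-[2-(tert-butyldiphenylsilyloxy)ethyl]
Conditions: RhCl(PPh3)3 (1.2 equiv), toluene, 100 °C
Reagents that add atoms: none
Why: Tsuji–Wilkinson decarbonylation (formyl C–H oxidative addition, CO extrusion, C–H reductive elimination) should remove the activating group and leave C8 as the ring CH2 without touching C7, C12 or C15.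

**Step 7**
Reactants: 10 bridged lactone with C8 as CH2
Product: 12 terminal alkyne: cyclohexene with quaternary C12 (ethynyl C4≡C3H and 3-(Boc-amino)propyl), C13=C14 silyl enol ether (OSi(i-Pr)3 on C13), C15 tertiary OH and CH3, C7 2-(tert-butyldiphenylsilyloxy)ethyl; C15–OH, ethynyl and the C7 chain on one face, via bicyclic lactol 11 (not isolated)
Conditions: i-Bu2AlH (2.5 equiv), CH2Cl2, −78 °C; then MeOH, K2CO3, dimethyl (1-diazo-2-oxopropyl)phosphonate, −78 °C → rt
Reagents that add atoms: dimethyl (1-diazo-2-oxopropyl)phosphonate COP(=O)(OC)C(=[N+]=[N-])C(C)=O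
Why: Half-reduction of the lactone and Seyferth–Gilbert homologation of the hydroxy-aldehyde form of the lactol with the Ohira–Bestmann reagent should convert the lactone carbonyl C4 into the alkyne C4≡C3 and free the C15 hydroxyl, with no stereocentre involved.

**Step 8**
Reactants: 12 terminal alkyne; 13 oxirane
Product: 14 homopropargylic alcohol (C4≡C3–C2H2–C1H2–OH on C12; otherwise as 12)
Conditions: n-BuLi (3.2 equiv), THF, −78 °C; BF3·OEt2 (3.5 equiv); oxirane (5 equiv), −78 °C; H2O quench
Reagents that add atoms: none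
Why: BF3-promoted opening of oxirane by the lithium acetylide (alkynylborate epoxide opening) should add C2–C1 at carbon only, since the lithium alkoxide and carbamate anion do not open the epoxide at −78 °C.

**Step 9**
Reactants: 14 homopropargylic alcohol
Product: 16 primary chloride (C1–Cl; otherwise as 14), via primary mesylate 15 (not isolated)
Conditions: CH3SO2Cl (1.1 equiv), Et3N, CH2Cl2, −20 °C; then LiCl (5 equiv), DMF, 40 °C
Reagents that add atoms: lithium chloride [Li+].[Cl-] (methanesulfonyl chloride CS(=O)(=O)Cl supplies the sulfonyl group of 15 only)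
Why: Selective sulfonylation of the primary hydroxyl over the tertiary one and SN2 displacement by chloride should give a leaving group at C1 that survives every later step.

**Step 10**
Reactants: 16 primary chloride
Product: 17 β-hydroxy ketone (C13 ketone, C15 tertiary alcohol; otherwise as 16)
Conditions: Bu4NF (1.2 equiv), AcOH (1.2 equiv), THF, −20 °C
Reagents that add atoms: none
Why: Buffered fluoride cleaves the silyl enol ether much faster than the alkyl tert-butyldiphenylsilyl ether and avoids dehydration or retro-aldol cleavage of the aldol-type product.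

**Step 11**
Reactants: 17 β-hydroxy ketone
Product: 18 cis-1,3-diol (13S; C13–OH and C15–OH on the same face)
Conditions: Et2BOMe (1.2 equiv), THF/MeOH 4:1, −78 °C; NaBH4 (1.5 equiv); AcOH, then MeOH co-evaporation
Reagents that add atoms: none
Why: In the Narasaka–Prasad reduction the boron chelate between the C15 oxygen and the C13 carbonyl forces external hydride delivery to the opposite face, which sets C13 with its oxygen cis to the C15 oxygen.

**Step 12**
Reactants: 18 cis-1,3-diol
Product: 19 diacetate (C13–OAc and C15–OAc)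
Conditions: Ac2O (6 equiv), 4-(dimethylamino)pyridine (1 equiv), Et3N, CH2Cl2, 35 °C
Reagents that add atoms: acetic anhydride CC(=O)OC(C)=O
Why: Nucleophilic-catalysed (Steglich-type) acylation should acetylate the secondary and the tertiary alcohol, while the much less nucleophilic carbamate N–H is expected to stay free.

**Step 13**
Reactants: 19 diacetate
Product: 20 primary alcohol (C5–OH)
Conditions: HF·pyridine, pyridine/THF, 0 °C → rt
Reagents that add atoms: none
Why: Buffered fluoride desilylation removes the tert-butyldiphenylsilyl ether without harming acetates, carbamate, alkyne or chloride.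

**Step 14**
Reactants: 20 primary alcohol
Product: 21 alkynyl aldehyde (C5 aldehyde; a 5-alkynal)
Conditions: Dess–Martin periodinane (1.3 equiv), NaHCO3, CH2Cl2, 0 °C → rt
Reagents that add atoms: none
Why: Dess–Martin oxidation gives the aldehyde under neutral conditions, and lactol formation is excluded because C13 is already acetylated.

**Step 15**
Reactants: 21 alkynyl aldehyde
Product: 22 cis-hydrindanone enone: cyclopentanone fused to the cyclohexane at C7–C12, (E)-3-chloropropylidene at C4, C13 and C15 acetates, 3-(Boc-amino)propyl on C12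
Conditions: [Rh(BINAP)]BF4 (10 mol%, from [Rh(cod)2]BF4, rac-BINAP and H2), CH2Cl2, rt
Reagents that add atoms: none
Why: Intramolecular alkyne hydroacylation of a 5-alkynal (acyl–H oxidative addition to monovalent rhodium, cis-hydrometalation, reductive elimination) should form C4–C5 with the acyl group and H cis, which gives the (E)-alkylidene, and the ring fusion is already fixed cis by C7 and C12.

**Step 16**
Reactants: 22 cis-hydrindanone enone
Product: 24 target, (7S,12S,13S,15S)-diacetoxy azonine-fused hydrindenone, via primary ammonium trifluoroacetate 23 (not isolated)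
Conditions: CF3CO2H/CH2Cl2 1:9, 0 °C; evaporate; then K2CO3 (6 equiv), NaI (0.5 equiv), MeCN (0.002 M), 60 °C
Reagents that add atoms: none
Why: Acidolysis of the carbamate and intramolecular SN2 N-alkylation with iodide catalysis at high dilution should close the nine-membered ring, helped by the (E)-alkene that holds C1 close to the C9 amine.

**Compound list**
1 | 4-hydroxy-6-methyl-2H-pyran-2-one (triacetic acid lactone) | CC1=CC(O)=CC(=O)O1 | starting material
2 | tert-butyl (3-oxopropyl)carbamate | O=CCCNC(=O)OC(C)(C)C | starting material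
3 | tert-butyl [3-(4-hydroxy-6-methyl-2-oxo-2H-pyran-3-yl)propyl]carbamate | CC1=CC(O)=C(CCCNC(=O)OC(C)(C)C)C(=O)O1 | intermediate
4 | tert-butyl {3-[6-methyl-2-oxo-4-(triisopropylsilyloxy)-2H-pyran-3-yl]propyl}carbamate | CC1=CC(O[Si](C(C)C)(C(C)C)C(C)C)=C(CCCNC(=O)OC(C)(C)C)C(=O)O1 | intermediate
5 | but-3-en-1-ol | C=CCCO | starting material
6 | (but-3-en-1-yloxy)(tert-butyl)diphenylsilane | C=CCCO[Si](c1ccccc1)(c1ccccc1)C(C)(C)C | intermediate
7 | (E)-but-2-enal | C/C=C/C=O | starting material
8 | (E)-5-(tert-butyldiphenylsilyloxy)pent-2-enal | O=C/C=C/CCO[Si](c1ccccc1)(c1ccccc1)C(C)(C)C | intermediate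
9 | bridged lactone aldehyde (cycloadduct) | CC(C)(C)OC(=O)NCCC[C@]12C(=O)O[C@](C)(C=C1O[Si](C(C)C)(C(C)C)C(C)C)[C@H](C=O)[C@H]2CCO[Si](c1ccccc1)(c1ccccc1)C(C)(C)C | intermediate
10 | bridged lactone with C8 as CH2 | CC(C)(C)OC(=O)NCCC[C@]12C(=O)O[C@](C)(C=C1O[Si](C(C)C)(C(C)C)C(C)C)C[C@H]2CCO[Si](c1ccccc1)(c1ccccc1)C(C)(C)C | intermediate
11 | bicyclic lactol (anomer mixture) | CC(C)(C)OC(=O)NCCC[C@]12C(O)O[C@](C)(C=C1O[Si](C(C)C)(C(C)C)C(C)C)C[C@H]2CCO[Si](c1ccccc1)(c1ccccc1)C(C)(C)C | intermediate
12 | terminal alkyne | CC(C)(C)OC(=O)NCCC[C@]1(C#C)C(O[Si](C(C)C)(C(C)C)C(C)C)=C[C@@](C)(O)C[C@H]1CCO[Si](c1ccccc1)(c1ccccc1)C(C)(C)C | intermediate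
13 | oxirane | C1CO1 | starting material
14 | homopropargylic alcohol | CC(C)(C)OC(=O)NCCC[C@]1(C#CCCO)C(O[Si](C(C)C)(C(C)C)C(C)C)=C[C@@](C)(O)C[C@H]1CCO[Si](c1ccccc1)(c1ccccc1)C(C)(C)C | intermediate
15 | primary mesylate | CC(C)(C)OC(=O)NCCC[C@]1(C#CCCOS(C)(=O)=O)C(O[Si](C(C)C)(C(C)C)C(C)C)=C[C@@](C)(O)C[C@H]1CCO[Si](c1ccccc1)(c1ccccc1)C(C)(C)C | intermediate
16 | primary chloride | CC(C)(C)OC(=O)NCCC[C@]1(C#CCCCl)C(O[Si](C(C)C)(C(C)C)C(C)C)=C[C@@](C)(O)C[C@H]1CCO[Si](c1ccccc1)(c1ccccc1)C(C)(C)C | intermediate
17 | β-hydroxy ketone | CC(C)(C)OC(=O)NCCC[C@]1(C#CCCCl)C(=O)C[C@@](C)(O)C[C@H]1CCO[Si](c1ccccc1)(c1ccccc1)C(C)(C)C | intermediate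
18 | cis-1,3-diol | CC(C)(C)OC(=O)NCCC[C@]1(C#CCCCl)[C@@H](O)C[C@@](C)(O)C[C@H]1CCO[Si](c1ccccc1)(c1ccccc1)C(C)(C)C | intermediate
19 | diacetate | CC(C)(C)OC(=O)NCCC[C@]1(C#CCCCl)[C@@H](OC(C)=O)C[C@@](C)(OC(C)=O)C[C@H]1CCO[Si](c1ccccc1)(c1ccccc1)C(C)(C)C | intermediate
20 | primary alcohol | CC(C)(C)OC(=O)NCCC[C@]1(C#CCCCl)[C@@H](OC(C)=O)C[C@@](C)(OC(C)=O)C[C@H]1CCO | intermediate
21 | alkynyl aldehyde | CC(C)(C)OC(=O)NCCC[C@]1(C#CCCCl)[C@@H](OC(C)=O)C[C@@](C)(OC(C)=O)C[C@H]1CC=O | intermediate
22 | cis-hydrindanone enone | CC(=O)O[C@H]1C[C@@](C)(OC(C)=O)C[C@H]2CC(=O)/C(=C/CCCl)[C@]21CCCNC(=O)OC(C)(C)C | intermediate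
23 | primary ammonium trifluoroacetate | CC(=O)O[C@H]1C[C@@](C)(OC(C)=O)C[C@H]2CC(=O)/C(=C/CCCl)[C@]21CCC[NH3+].[O-]C(=O)C(F)(F)F | intermediate
24 | target | CC(=O)O[C@H]1C[C@@](C)(OC(C)=O)C[C@H]2CC(=O)/C3=C/CCNCCC[C@@]321 | target

Total step count: 16. Longest linear sequence: 14 steps (steps 1, 2 and 5–16, or equally 3, 4 and 5–16).

**Steps most likely to fail**

Step 5 (the proposed new method). The addition may stop after the first C–C bond (Mukaiyama–Michael pathway with silyl transfer), the Lewis acid may ionise the allylic C15–O bond of the adduct (vinylogous elimination to a cyclohexenone acid), or facial control may be low. The fallback uses auxiliary control with known chemistry, sets out from 6 and 4 and returns at 9. (S)-4-Benzyloxazolidin-2-one is N-acylated (n-BuLi, acryloyl chloride) to (S)-3-acryloyl-4-benzyloxazolidin-2-one F1. Cross-metathesis of F1 with 6 (second-generation Hoveyda–Grubbs catalyst) gives the (E)-enoyl imide F2. The Et2AlCl-promoted Diels–Alder reaction of F2 with 4 (CH2Cl2, −78 → −30 °C) should proceed through the chelated s-cis imide, with addition to the face opposite the benzyl group and the carbonyl endo, to give the imide cycloadduct F3. LiSEt (THF, 0 °C) then gives the S-ethyl thioester F4 and releases the auxiliary, and Fukuyama reduction (Et3SiH, Pd/C, acetone) returns aldehyde 9.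

Step 6. Decarbonylation of the hindered secondary aldehyde may be slower than thermal extrusion of CO2 from the bridged lactone. The fallback sets out from 9 and returns at 10 without heating. Pinnick oxidation (NaClO2, NaH2PO4, 2-methylbut-2-ene, t-BuOH/H2O, 0 °C) gives the carboxylic acid F5. Coupling with N-hydroxypyridine-2-thione (dicyclohexylcarbodiimide, CH2Cl2, dark) gives the Barton ester F6, and visible-light irradiation with t-BuSH at rt (Barton reductive decarboxylation) gives 10.

Step 16. Intermolecular N-alkylation (oligomerisation) or condensation of the free primary amine with the enone may outrun nine-membered ring closure, and the acid may ionise the tertiary acetate. The fallback replaces the amine nucleophile by a sulfonamide anion; it sets out from 22 and returns at 24. Brief CF3CO2H treatment gives 23, and 2-nitrobenzenesulfonyl chloride with Et3N gives the 2-nitrobenzenesulfonamide F7. Cs2CO3 and Bu4NI (MeCN, 0.002 M, 60 °C) close the ring to the N-(2-nitrobenzenesulfonyl) azonine F8, and PhSH with K2CO3 (MeCN, rt) removes the sulfonyl group to give 24.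

**Further compounds**
F1 | step 5 | (S)-3-acryloyl-4-benzyloxazolidin-2-one | C=CC(=O)N1[C@@H](Cc2ccccc2)COC1=O
F2 | step 5 | (S)-4-benzyl-3-[(E)-5-(tert-butyldiphenylsilyloxy)pent-2-enoyl]oxazolidin-2-one | O=C(/C=C/CCO[Si](c1ccccc1)(c1ccccc1)C(C)(C)C)N1[C@@H](Cc2ccccc2)COC1=O
F3 | step 5 | imide cycloadduct (9 with C(=O)-oxazolidinone in place of formyl) | CC(C)(C)OC(=O)NCCC[C@]12C(=O)O[C@](C)(C=C1O[Si](C(C)C)(C(C)C)C(C)C)[C@H](C(=O)N3[C@@H](Cc4ccccc4)COC3=O)[C@H]2CCO[Si](c1ccccc1)(c1ccccc1)C(C)(C)C
F4 | step 5 | S-ethyl thioester of the cycloadduct | CC(C)(C)OC(=O)NCCC[C@]12C(=O)O[C@](C)(C=C1O[Si](C(C)C)(C(C)C)C(C)C)[C@H](C(=O)SCC)[C@H]2CCO[Si](c1ccccc1)(c1ccccc1)C(C)(C)C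
F5 | step 6 | carboxylic acid from 9 | CC(C)(C)OC(=O)NCCC[C@]12C(=O)O[C@](C)(C=C1O[Si](C(C)C)(C(C)C)C(C)C)[C@H](C(=O)O)[C@H]2CCO[Si](c1ccccc1)(c1ccccc1)C(C)(C)C
F6 | step 6 | Barton ester (N-acyloxypyridine-2-thione) | CC(C)(C)OC(=O)NCCC[C@]12C(=O)O[C@](C)(C=C1O[Si](C(C)C)(C(C)C)C(C)C)[C@H](C(=O)ON3C=CC=CC3=S)[C@H]2CCO[Si](c1ccccc1)(c1ccccc1)C(C)(C)C
F7 | step 16 | 2-nitrobenzenesulfonamide of the primary amine | CC(=O)O[C@H]1C[C@@](C)(OC(C)=O)C[C@H]2CC(=O)/C(=C/CCCl)[C@]21CCCNS(=O)(=O)c1ccccc1[N+](=O)[O-]
F8 | step 16 | N-(2-nitrobenzenesulfonyl) azonine | CC(=O)O[C@H]1C[C@@](C)(OC(C)=O)C[C@H]2CC(=O)/C3=C/CCN(CCC[C@@]321)S(=O)(=O)c1ccccc1[N+](=O)[O-]
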